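The leftover comes first: in Saturday's run at 8.00 h, 43.6% of the starting complex is neither singly nor doubly exchanged.

| flask | starting complex | incoming ligand | protic impurity | scavenger | remark | time |
|---|---|---|---|---|---|---|
| Saturday's | 0.050 M | 0.075 M | 0.010 M | 0.060 M | run made earlier |  |
| Monday's | 0.050 M | 0.30 M | 0.010 M | 0.060 M | run made earlier |  |
| flask | 0.050 M | 0.150 M | 0.0100 M | 0.0600 M |  | 8.0 h |

| run | time / h | complex with one exchanged / % | complex with two exchanged / % |
|---|---|---|---|
| Saturday's | 2.00 | 22.0 | 0 |
| Saturday's | 4.00 | 36.6 | 1.0 |
| Saturday's | 6.00 | 46.6 | 1.2 |
| Saturday's | 8.00 | 55.4 | 1.0 |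
| Monday's | 1.00 | 41.5 | 2.8 |
| Monday's | 3.00 | 72.4 | 6.1 |
| Monday's | 5.00 | 77.9 | 10.5 |
| Monday's | 8.00 | 74.4 | 20.0 |

(readings scatter by 1 percentage point)



- equivalents of incoming ligand to starting complex, everything else as given, that leave most complex with one exchanged at 8.0 h
- the amount of complex with one exchanged then, in percent of the starting complex charged
- the amount of complex with one exchanged with the amounts as given

Take the first exchange as second order, rate = k·c(starting complex)·c(incoming ligand). This integrates in closed form. With a and b the charged c(incoming ligand) and c(starting complex), the unchanged fraction is f = (a−b)/(a·exp((a−b)kt)−b). Saturday's leftover, taken as unchanged complex, reads k = 1.79 L mol⁻¹ h⁻¹, the exchange constant, the rate of first exchange per unit of both concentrations.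

Two views then part over the scavenger. The forecast holds that it is the wall, after the impurity has taken its share: “Scavenger exhaustion near 3.6 equiv pulls it to about 3.8 equiv”. It gives 3.8 equiv, 79.5% there, and 76.5% as charged.

My view differs. Monday's leftover at 8.00 h is 5.60%, while f gives 2.32%. That gap of 3.3 percentage points is smaller than the impurity's charge, 20.0% of the complex, so I book it to impurity eating starting complex and count the full scavenger charge as free for released ligand. Released ligand as read on Monday, 114% of the complex, is then less than the scavenger charge of 120%.

For the flask, f = 17.3%, and the load, first-exchange release over charged scavenger, is 0.689. Since Monday, charged with more ligand than this flask, reads under the scavenger charge, I expect the flask's optimum above the forecast's, towards the 4.2 equiv it names for no reversal.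

The flask gives 73.3% as charged, and its optimum is 4.50 equiv with 77.6%, higher in ligand than the forecast's.

    protic impurity + starting complex → quenched substrate (k = 1.75 L mol⁻¹ h⁻¹)
    complex with one exchanged + incoming ligand ⇌ leaving ligand + complex with two exchanged (K = 1.22, k = 0.149 L mol⁻¹ h⁻¹)
    scavenger + leaving ligand → scavenged by-product (k = 424 L mol⁻¹ h⁻¹)
    leaving ligand + incoming ligand ⇌ idle adduct, settled at all times (K = 7.50 L mol⁻¹)
    starting complex + incoming ligand ⇌ leaving ligand + complex with one exchanged (K = 31.9, k = 1.88 L mol⁻¹ h⁻¹)

The scavenger view has its region in the neighbouring flask charged with 0.20 M of starting complex, which is 0.750 equiv of ligand. There f = 39.4% and the load is 2.02, above the flask's. That neighbour has scavenger, its limiting reagent, at 0%, with leaving ligand standing at 0.0490 M. Its complex with one exchanged ends at 54.4%.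

The earlier runs and the new flask stem from a simulated flask with constants of no real substance; scatter was added.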